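**Assumption:** natural (2S)-(−)-naringenin (≥98% ee, checked by chiral HPLC), 2,4,6-trihydroxybenzaldehyde and 4-ethynylphenylboronic acid are taken as catalogue compounds.

**Retrosynthetic overview**
- The only stereocentre (C2 of the flavanone) is bought in (2S)-naringenin. The three flavanone rings are never rebuilt and never see anything more basic than a tertiary amine.
- The diaryl ether is cut at the O–C(phenylene) bond: a C6 phenol of the flavanone plus an arylboronic acid (Chan–Lam coupling). The C6 phenol comes from naringenin by 7-O-methylation, 5-OH-directed C6 iodination, MOM protection and borylation/oxidation.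
- The flavone pyranone is cut back to an isoxazole (a masked 1,3-dicarbonyl). The isoxazole ring is formed by a nitrile oxide–alkyne [3+2] cycloaddition between 2,4,6-tris(benzyloxy)benzonitrile oxide and 4-ethynylphenylboronic acid.
- Ring order: flavanone rings bought → isoxazole ring by [3+2] → after the ether coupling, N–O hydrogenolysis and acid cyclodehydration turn the isoxazole into the flavone pyranone last, with all protecting groups removed in the same operation.

**Route**

Step 1
Reactants: 1 (2S)-naringenin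
Product: 2 (2S)-sakuranetin, i.e. (2S)-5-hydroxy-2-(4-hydroxyphenyl)-7-methoxychroman-4-one
Conditions: MeOH (1.1 equiv), PPh3, DIAD, THF, 0 °C → rt
Reagents that add atoms: methanol, CO
Why: Mitsunobu etherification is pKa-driven, so the most acidic 7-OH (para to the carbonyl) is methylated ahead of the 4'-OH and the chelated 5-OH under neutral conditions that leave the bought C2 centre untouched.

Step 2
Reactants: 2 (2S)-sakuranetin
Product: 3 (2S)-5-hydroxy-2-(4-hydroxyphenyl)-6-iodo-7-methoxychroman-4-one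
Conditions: BnMe3N+ ICl2− (1.05 equiv), CaCO3, CH2Cl2–MeOH, rt
Reagents that add atoms: benzyltrimethylammonium dichloroiodate, C[N+](C)(C)Cc1ccccc1.Cl[I-]Cl
Why: Electrophilic aromatic iodination in which the phloroglucinol-type A ring is far more nucleophilic than the B-ring phenol and the free, chelated 5-OH steers the electrophile to its ortho position C6; CaCO3 only scavenges HCl, so C2 is not touched.

Step 3
Reactants: 3 (2S)-6-iodosakuranetin
Product: 4 (2S)-6-iodo-7-methoxy-5-(methoxymethoxy)-2-[4-(methoxymethoxy)phenyl]chroman-4-one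
Conditions: MOMCl (5 equiv), iPr2NEt, Bu4NI (cat.), CH2Cl2, 0 → 40 °C
Reagents that add atoms: chloromethyl methyl ether (MOMCl), COCCl
Why: O-alkylation (Williamson-type acetal formation) in which the 4'-OH reacts at 0 °C and the chelated 5-OH, acidified by the ortho iodine, follows on warming with iodide catalysis; Hünig's base is too weak to enolise C3, so the flavanone does not open.

Step 4
Reactants: 4 bis-MOM 6-iodoflavanone
Product: 6 (2S)-6-hydroxy-7-methoxy-5-(methoxymethoxy)-2-[4-(methoxymethoxy)phenyl]chroman-4-one, via C6 pinacol boronate 5 (not isolated)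
Conditions: B2pin2, Pd(OAc)2/SPhos, KOAc, dioxane, 80 °C; then Oxone (1.1 equiv), acetone–H2O, 0 °C, 10 min
Reagents that add atoms: bis(pinacolato)diboron, CC1(C)OB(OC1(C)C)B1OC(C)(C)C(C)(C)O1 (Bpin of 5 only); potassium peroxymonosulfate (Oxone), [K+].[O-]S(=O)(=O)OO (the new O of 6)
Why: Miyaura borylation (Pd/SPhos for the di-ortho-substituted iodide, KOAc cannot enolise C3) followed by ipso-oxidation of the C–B bond (1,2-aryl shift from boron to oxygen) puts the hydroxyl exactly where the iodine was without any base.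

Step 5
Reactants: 7 2,4,6-trihydroxybenzaldehyde
Product: 8 2,4,6-tris(benzyloxy)benzaldehyde
Conditions: BnBr (4 equiv), K2CO3, DMF, 70 °C
Reagents that add atoms: benzyl bromide, BrCc1ccccc1
Why: Exhaustive Williamson O-benzylation; the formyl group lowers the ring nucleophilicity enough to suppress C-benzylation, and heat with excess reagent takes the chelated ortho-OH groups.

Step 6
Reactants: 8 2,4,6-tris(benzyloxy)benzaldehyde
Product: 9 (E)-2,4,6-tris(benzyloxy)benzaldehyde oxime
Conditions: NH2OH·HCl, NaOAc, EtOH–THF, 50 °C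
Reagents that add atoms: hydroxylamine hydrochloride, NO.Cl
Why: Condensation of the aldehyde with hydroxylamine (oxime formation) gives the E-aldoxime.

Step 7
Reactants: 9 (E)-2,4,6-tris(benzyloxy)benzaldehyde oxime; 10 4-ethynylphenylboronic acid
Product: 12 [4-[3-[2,4,6-tris(benzyloxy)phenyl]-1,2-oxazol-5-yl]phenyl]boronic acid, via nitrile oxide 11 (not isolated)
Conditions: aq. NaOCl, CH2Cl2, 0 °C; organic phase separated and dried; then 10, THF–toluene, 70 °C
Reagents that add atoms: none
Why: Oxime dehydrogenation gives a di-ortho-substituted nitrile oxide that cannot dimerise, and its thermal Huisgen 1,3-dipolar [3+2] cycloaddition to the terminal arylalkyne closes the isoxazole regioselectively (3,5-diaryl), the ring whose C3–C4–C5 atoms become C4–C3–C2 of the flavone pyranone.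

Step 8
Reactants: 6 C6 phenol of the flavanone; 12 isoxazolyl-phenylboronic acid (2 equiv)
Product: 13 (2S)-7-methoxy-5-(methoxymethoxy)-2-[4-(methoxymethoxy)phenyl]-6-[4-[3-[2,4,6-tris(benzyloxy)phenyl]-1,2-oxazol-5-yl]phenoxy]chroman-4-one
Conditions: Cu(OAc)2 (2 equiv), pyridine (5 equiv), 4 Å MS, CH2Cl2, dry air, rt, 48 h
Reagents that add atoms: none
Why: Chan–Lam oxidative C–O coupling arylates the single free phenol with the arylboronic acid at room temperature with only pyridine as base, so the base-labile C2 centre survives.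

Step 9
Reactants: 13 protected isoxazole diaryl ether
Product: 15 (2S)-6-[4-(5,7-dihydroxy-4-oxo-4H-chromen-2-yl)phenoxy]-5-hydroxy-2-(4-hydroxyphenyl)-7-methoxychroman-4-one (target CNP0269971.1), via Z-enaminone 14 (not isolated)
Conditions: H2 (1 atm), 10% Pd/C, EtOAc–MeOH, rt; filter; then 2 M HCl, MeOH–H2O, 50 °C
Reagents that add atoms: water, O
Why: Hydrogenolysis removes the three benzyl ethers and cleaves the isoxazole N–O bond to the Z-enaminone, and aqueous HCl/MeOH then hydrolyses it (the new C4=O oxygen comes from water), closes the pyranone by cyclodehydration onto a freed ortho-OH and cleaves both MOM ethers, acid leaving the (2S) centre in place.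

**Compound list**

1 | (2S)-naringenin, (2S)-5,7-dihydroxy-2-(4-hydroxyphenyl)chroman-4-one | Oc1cc2c(c(O)c1)C(=O)C[C@@H](c1ccc(O)cc1)O2 | starting material
2 | (2S)-sakuranetin, (2S)-5-hydroxy-2-(4-hydroxyphenyl)-7-methoxychroman-4-one | COc1cc2c(c(O)c1)C(=O)C[C@@H](c1ccc(O)cc1)O2 | intermediate
3 | (2S)-5-hydroxy-2-(4-hydroxyphenyl)-6-iodo-7-methoxychroman-4-one | COc1cc2c(c(O)c1I)C(=O)C[C@@H](c1ccc(O)cc1)O2 | intermediate
4 | (2S)-6-iodo-7-methoxy-5-(methoxymethoxy)-2-[4-(methoxymethoxy)phenyl]chroman-4-one | COc1cc2c(c(OCOC)c1I)C(=O)C[C@@H](c1ccc(OCOC)cc1)O2 | intermediate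
5 | (2S)-7-methoxy-5-(methoxymethoxy)-2-[4-(methoxymethoxy)phenyl]-6-(4,4,5,5-tetramethyl-1,3,2-dioxaborolan-2-yl)chroman-4-one | COc1cc2c(c(OCOC)c1B3OC(C)(C)C(C)(C)O3)C(=O)C[C@@H](c1ccc(OCOC)cc1)O2 | intermediate (not isolated)
6 | (2S)-6-hydroxy-7-methoxy-5-(methoxymethoxy)-2-[4-(methoxymethoxy)phenyl]chroman-4-one | COc1cc2c(c(OCOC)c1O)C(=O)C[C@@H](c1ccc(OCOC)cc1)O2 | intermediate
7 | 2,4,6-trihydroxybenzaldehyde | O=Cc1c(O)cc(O)cc1O | starting material
8 | 2,4,6-tris(benzyloxy)benzaldehyde | O=Cc1c(OCc2ccccc2)cc(OCc2ccccc2)cc1OCc1ccccc1 | intermediate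
9 | (E)-2,4,6-tris(benzyloxy)benzaldehyde oxime | O/N=C/c1c(OCc2ccccc2)cc(OCc2ccccc2)cc1OCc1ccccc1 | intermediate
10 | 4-ethynylphenylboronic acid | C#Cc1ccc(cc1)B(O)O | starting material
11 | 2,4,6-tris(benzyloxy)benzonitrile oxide | [O-][N+]#Cc1c(OCc2ccccc2)cc(OCc2ccccc2)cc1OCc1ccccc1 | intermediate (not isolated)
12 | [4-[3-[2,4,6-tris(benzyloxy)phenyl]-1,2-oxazol-5-yl]phenyl]boronic acid | OB(O)c1ccc(cc1)-c1cc(no1)-c1c(OCc2ccccc2)cc(OCc2ccccc2)cc1OCc1ccccc1 | intermediate
13 | (2S)-7-methoxy-5-(methoxymethoxy)-2-[4-(methoxymethoxy)phenyl]-6-[4-[3-[2,4,6-tris(benzyloxy)phenyl]-1,2-oxazol-5-yl]phenoxy]chroman-4-one | COc1cc2c(c(OCOC)c1Oc1ccc(cc1)-c1cc(no1)-c1c(OCc3ccccc3)cc(OCc3ccccc3)cc1OCc1ccccc1)C(=O)C[C@@H](c1ccc(OCOC)cc1)O2 | intermediate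
14 | (2S)-6-[4-[(Z)-3-amino-3-(2,4,6-trihydroxyphenyl)prop-2-enoyl]phenoxy]-7-methoxy-5-(methoxymethoxy)-2-[4-(methoxymethoxy)phenyl]chroman-4-one | COc1cc2c(c(OCOC)c1Oc1ccc(cc1)C(=O)/C=C(\N)c1c(O)cc(O)cc1O)C(=O)C[C@@H](c1ccc(OCOC)cc1)O2 | intermediate (not isolated)
15 | (2S)-6-[4-(5,7-dihydroxy-4-oxo-4H-chromen-2-yl)phenoxy]-5-hydroxy-2-(4-hydroxyphenyl)-7-methoxychroman-4-one | COc1cc2c(c(O)c1Oc1ccc(-c3cc(=O)c4c(O)cc(O)cc4o3)cc1)C(=O)C[C@@H](c1ccc(O)cc1)O2 | target

**Totals**
Total step count: 9. Longest linear sequence: 6 (steps 1, 2, 3, 4, 8, 9).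

**Steps most likely to fail, with fallbacks**

Step 2 carries two selectivity risks: C6 against C8, and the A ring against the still-free B-ring phenol. The fallback changes the protecting-group order so that the B ring cannot compete and the chelated 5-OH is the only phenol left to direct the electrophile. It sets out from 2. MOMCl (1.1 equiv) and iPr2NEt at 0 °C alkylate only the 4'-OH and give (2S)-5-hydroxy-7-methoxy-2-[4-(methoxymethoxy)phenyl]chroman-4-one F1. Iodination with BnMe3N+ ICl2−/CaCO3 then gives (2S)-5-hydroxy-6-iodo-7-methoxy-2-[4-(methoxymethoxy)phenyl]chroman-4-one F2, with any 8-iodo isomer removed by chromatography. MOM protection of the 5-OH (MOMCl, iPr2NEt, Bu4NI, 40 °C) returns to the route at 4.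

Step 8 couples a di-ortho-substituted phenol with a bulky, Lewis-basic boronic acid and may stall. The fallback makes the C–O bond without copper, by ligand coupling on iodine(III) with a small aryl group, and uses the [3+2] cycloaddition itself as the fragment union. It sets out from 6. Deprotonation with t-BuOK (1.0 equiv, THF, 0 °C) and arylation with commercial bis(4-bromophenyl)iodonium triflate give (2S)-6-(4-bromophenoxy)-7-methoxy-5-(methoxymethoxy)-2-[4-(methoxymethoxy)phenyl]chroman-4-one F3. Base-free Stille coupling with tributyl(ethynyl)stannane (Pd(PPh3)4, toluene, 100 °C) gives (2S)-6-(4-ethynylphenoxy)-7-methoxy-5-(methoxymethoxy)-2-[4-(methoxymethoxy)phenyl]chroman-4-one F4. Cycloaddition of F4 with nitrile oxide 11 (made from 9 as in step 7; toluene, 70 °C) returns to the route at 13.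

Step 9 asks for debenzylation, N–O cleavage, enaminone hydrolysis, cyclodehydration and MOM removal in one operation on the epimerisable flavanone. The risks are a stalled 4-amino/imino intermediate and erosion of ee in warm acid. The fallback unmasks the flavone on the achiral fragment before the ether coupling, so the flavanone only has to survive a mild MOM cleavage. It sets out from 12. H2 over Pd/C gives [4-[(Z)-3-amino-3-(2,4,6-trihydroxyphenyl)prop-2-enoyl]phenyl]boronic acid F5 (not isolated), which hot aqueous HCl/dioxane converts into [4-(5,7-dihydroxy-4-oxo-4H-chromen-2-yl)phenyl]boronic acid F6. MOMCl/iPr2NEt protects the 7-OH (the chelated 5-OH stays free and is inert in the coupling) and gives [4-[5-hydroxy-7-(methoxymethoxy)-4-oxo-4H-chromen-2-yl]phenyl]boronic acid F7. Chan–Lam coupling of F7 with 6 under the conditions of step 8 gives (2S)-6-[4-[5-hydroxy-7-(methoxymethoxy)-4-oxo-4H-chromen-2-yl]phenoxy]-7-methoxy-5-(methoxymethoxy)-2-[4-(methoxymethoxy)phenyl]chroman-4-one F8. HCl in MeOH at 40 °C removes the three MOM groups and arrives at the target 15.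

**Further compounds**

F1 | step 2 | (2S)-5-hydroxy-7-methoxy-2-[4-(methoxymethoxy)phenyl]chroman-4-one | COc1cc2c(c(O)c1)C(=O)C[C@@H](c1ccc(OCOC)cc1)O2
F2 | step 2 | (2S)-5-hydroxy-6-iodo-7-methoxy-2-[4-(methoxymethoxy)phenyl]chroman-4-one | COc1cc2c(c(O)c1I)C(=O)C[C@@H](c1ccc(OCOC)cc1)O2
F3 | step 8 | (2S)-6-(4-bromophenoxy)-7-methoxy-5-(methoxymethoxy)-2-[4-(methoxymethoxy)phenyl]chroman-4-one | COc1cc2c(c(OCOC)c1Oc1ccc(Br)cc1)C(=O)C[C@@H](c1ccc(OCOC)cc1)O2
F4 | step 8 | (2S)-6-(4-ethynylphenoxy)-7-methoxy-5-(methoxymethoxy)-2-[4-(methoxymethoxy)phenyl]chroman-4-one | COc1cc2c(c(OCOC)c1Oc1ccc(C#C)cc1)C(=O)C[C@@H](c1ccc(OCOC)cc1)O2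
F5 | step 9 | [4-[(Z)-3-amino-3-(2,4,6-trihydroxyphenyl)prop-2-enoyl]phenyl]boronic acid | OB(O)c1ccc(cc1)C(=O)/C=C(\N)c1c(O)cc(O)cc1O
F6 | step 9 | [4-(5,7-dihydroxy-4-oxo-4H-chromen-2-yl)phenyl]boronic acid | O=c1cc(-c2ccc(cc2)B(O)O)oc2cc(O)cc(O)c12
F7 | step 9 | [4-[5-hydroxy-7-(methoxymethoxy)-4-oxo-4H-chromen-2-yl]phenyl]boronic acid | O=c1cc(-c2ccc(cc2)B(O)O)oc2cc(OCOC)cc(O)c12
F8 | step 9 | (2S)-6-[4-[5-hydroxy-7-(methoxymethoxy)-4-oxo-4H-chromen-2-yl]phenoxy]-7-methoxy-5-(methoxymethoxy)-2-[4-(methoxymethoxy)phenyl]chroman-4-one | COc1cc2c(c(OCOC)c1Oc1ccc(cc1)-c1cc(=O)c3c(O)cc(OCOC)cc3o1)C(=O)C[C@@H](c1ccc(OCOC)cc1)O2
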